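**Retrosynthetic overview**

1. Last step: both lactone rings close in one anionic cascade from the open precursor 14 (saturated lactone of half B, then butenolide of half A). The same operation sets C-3 of lactone B and C-7a of the butenolide.
2. 14 comes from two radical C–C bond formations at the two α-carbons of one adipate linchpin, diethyl meso-2,5-dibromoadipate, one to each of two enantiomeric silyl enol ethers (5 and 13).
3. 5 and 13 come from cyclobutane fragmentation of the two enantiomeric 4-vinylverbanones, made by conjugate vinylation of (+)- and (−)-verbenone.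
4. Ring order: the two cyclohexane rings come ready-made from verbenone, in mirror-image form as the target requires; no further ring is formed until lactone B and butenolide A close together in step 8.

Assumption: the SMILES is taken as drawn (the butenolide half carries the mirror-image carbocycle of the saturated half, 5R,6R against 5S,6S), and both verbenones are used enantiopure.

Half A is the butenolide half; half B is the saturated-lactone half.

**Step 1**
Reactants: 1 (1R,5R)-(+)-verbenone; 2 vinylmagnesium bromide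
Product: 3 (1R,4S,5S)-4-ethenyl-4,6,6-trimethylbicyclo[3.1.1]heptan-2-one
Conditions: 2 (1.5 equiv), CuBr·SMe2 (10 mol %), THF, −40 → 0 °C; 1 M HCl
Reagents that add atoms: vinylmagnesium bromide (2), C=C[Mg]Br
Why: Copper-catalysed conjugate (1,4-) addition of the vinyl Grignard reagent, which approaches the enone face opposite to the gem-dimethyl bridge, so the new quaternary centre (4S) carries the vinyl group anti and the methyl group syn to that bridge.

**Step 2**
Reactants: 3 (1R,4S,5S)-4-ethenyl-4,6,6-trimethylbicyclo[3.1.1]heptan-2-one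
Product: 5 trimethyl{[(4S,5S)-5-ethenyl-5-methyl-4-(prop-1-en-2-yl)cyclohex-1-en-1-yl]oxy}silane, via tertiary iodide silyl enol ether 4 (not isolated)
Conditions: TMSCl, NaI, MeCN, 0 → 25 °C; then DBU, 40 °C
Reagents that add atoms: chlorotrimethylsilane, C[Si](C)(C)Cl
Why: Iodotrimethylsilane made in the flask silylates the carbonyl oxygen and the strained C1–C6 cyclobutane bond, aligned with the C=O π system, breaks toward the tertiary carbon (silyl iodide fragmentation of a cyclobutyl ketone, a Grob-type ring opening) to give the regiodefined silyl enol ether 4, whose tertiary iodide then loses HI by E2 toward a methyl group because the ring C–H is shielded by the neighbouring quaternary carbon; no stereocentre is touched, so the methyl group ends up cis and the vinyl group trans to the isopropenyl group.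

**Step 3**
Reactants: 5 trimethyl{[(4S,5S)-5-ethenyl-5-methyl-4-(prop-1-en-2-yl)cyclohex-1-en-1-yl]oxy}silane; 6 diethyl meso-2,5-dibromohexanedioate
Product: 7 diethyl 2-bromo-5-[(1R,4S,5S)-4-ethenyl-4-methyl-2-oxo-5-(prop-1-en-2-yl)cyclohexyl]hexanedioate (epimer mixture at C-2 and C-5 of the chain)
Conditions: 6 (4 equiv), fac-Ir(ppy)3 (1 mol %), 2,6-lutidine, MeCN, blue LEDs, 25 °C; then TsOH·H2O (5 mol %), CH2Cl2, 25 °C
Reagents that add atoms: diethyl meso-2,5-dibromohexanedioate (6), CCOC(=O)[C@H](Br)CC[C@H](Br)C(=O)OCC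
Why: Visible-light photoredox α-alkylation of a silyl enol ether with an α-bromo ester (radical addition, then oxidation of the α-silyloxy radical and loss of the silyl group), in which the electrophilic ester radical prefers the electron-rich enol ether carbon over the two unactivated alkenes and the excess of 6 holds the reaction at mono-alkylation; the acid treatment equilibrates the new ring stereocentre to the equatorial (1R) position cis to the isopropenyl group, while the two ester α-carbons stay as epimer mixtures that step 8 corrects or erases.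

**Step 4**
Reactants: 7 diethyl 2-bromo-5-[(1R,4S,5S)-4-ethenyl-4-methyl-2-oxo-5-(prop-1-en-2-yl)cyclohexyl]hexanedioate
Product: 9 diethyl 2-bromo-5-[(1R,2R,4S,5S)-4-ethenyl-4-methyl-5-(prop-1-en-2-yl)-2-(triethylsilyloxy)cyclohexyl]hexanedioate, via lithium alkoxide 8 (not isolated)
Conditions: LiBH(s-Bu)3, THF, −78 °C; then TESOTf, 2,6-lutidine (cat.), −78 °C
Reagents that add atoms: triethylsilyl trifluoromethanesulfonate, CC[Si](CC)(CC)OS(=O)(=O)C(F)(F)F
Why: Diastereoselective ketone reduction by a bulky trialkylborohydride, which delivers hydride from the equatorial direction (the axial one is blocked by the axial ring methyl group) to give the axial alkoxide (2R) cis to the side chain; silylation at −78 °C stops the alkoxide from attacking the neighbouring ester, so this ring closure is held back for step 8.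

**Step 5**
Reactants: 10 (1S,5S)-(−)-verbenone; 2 vinylmagnesium bromide
Product: 11 (1S,4R,5R)-4-ethenyl-4,6,6-trimethylbicyclo[3.1.1]heptan-2-one
Conditions: 2 (1.5 equiv), CuBr·SMe2 (10 mol %), THF, −40 → 0 °C; 1 M HCl
Reagents that add atoms: vinylmagnesium bromide (2), C=C[Mg]Br
Why: Mirror image of step 1: copper-catalysed conjugate addition anti to the gem-dimethyl bridge sets the quaternary centre as 4R.

**Step 6**
Reactants: 11 (1S,4R,5R)-4-ethenyl-4,6,6-trimethylbicyclo[3.1.1]heptan-2-one
Product: 13 trimethyl{[(4R,5R)-5-ethenyl-5-methyl-4-(prop-1-en-2-yl)cyclohex-1-en-1-yl]oxy}silane, via tertiary iodide silyl enol ether 12 (not isolated)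
Conditions: TMSCl, NaI, MeCN, 0 → 25 °C; then DBU, 40 °C
Reagents that add atoms: chlorotrimethylsilane, C[Si](C)(C)Cl
Why: Mirror image of step 2: silyl iodide fragmentation of the cyclobutyl ketone followed by E2 loss of HI toward a methyl group, with both stereocentres carried over unchanged.

**Step 7**
Reactants: 13 trimethyl{[(4R,5R)-5-ethenyl-5-methyl-4-(prop-1-en-2-yl)cyclohex-1-en-1-yl]oxy}silane; 9 diethyl 2-bromo-5-[(1R,2R,4S,5S)-4-ethenyl-4-methyl-5-(prop-1-en-2-yl)-2-(triethylsilyloxy)cyclohexyl]hexanedioate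
Product: 14 diethyl 2-[(4R,5R)-4-ethenyl-4-methyl-2-oxo-5-(prop-1-en-2-yl)cyclohexyl]-5-[(1R,2R,4S,5S)-4-ethenyl-4-methyl-5-(prop-1-en-2-yl)-2-(triethylsilyloxy)cyclohexyl]hexanedioate (epimer mixture at C-1 of the oxocyclohexyl ring and at C-2 and C-5 of the chain)
Conditions: 13 (1.5 equiv), fac-Ir(ppy)3 (1 mol %), 2,6-lutidine, MeCN, blue LEDs, 25 °C
Reagents that add atoms: none
Why: The same photoredox radical α-alkylation of a silyl enol ether as in step 3 now joins the two halves; the new stereocentres (ring carbon next to the ketone and the ester α-carbon) are not controlled and need not be, because both become sp2 in the butenolide.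

**Step 8**
Reactants: 14 diethyl 2-[(4R,5R)-4-ethenyl-4-methyl-2-oxo-5-(prop-1-en-2-yl)cyclohexyl]-5-[(1R,2R,4S,5S)-4-ethenyl-4-methyl-5-(prop-1-en-2-yl)-2-(triethylsilyloxy)cyclohexyl]hexanedioate
Product: 18 target (5R,6R,7aR)-6-ethenyl-3-{2-[(3S,3aR,5S,6S,7aR)-6-ethenyl-6-methyl-2-oxo-5-(prop-1-en-2-yl)octahydro-1-benzofuran-3-yl]ethyl}-6-methyl-5-(prop-1-en-2-yl)-5,6,7,7a-tetrahydro-1-benzofuran-2(4H)-one, via lactone keto ester 15 (not isolated), via dipotassium bis-enolate 16 (not isolated), via deconjugated butenolide isomer 17 (not isolated)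
Conditions: TASF, THF, 0 °C; KN(SiMe3)2 (4.5 equiv), −78 → 0 °C; recool, 2,6-di-tert-butylphenol (6 equiv), −78 → 25 °C, 3 h; 0.5 M HCl work-up
Reagents that add atoms: none
Why: Proposed new method: fluoride frees the axial alkoxide, which closes the cis-fused lactone of half B on the adjacent equatorial ester (desilylative lactonisation), and excess potassium amide then converts the γ-keto ester of half A into its enolate, whose oxygen acylates intramolecularly (5-exo; C-acylation would give a bridged, non-enolisable diketone, and Dieckmann closure of the adipate core has no stabilised enolate to end in because both α-carbons are tertiary, so both are reversible) and whose product loses a further proton to the aromatic 2-oxidofuran, while lactone B becomes its enolate; the hindered phenol at −78 °C protonates C-3 of lactone B from the convex face (kinetic protonation of a cis-fused lactone enolate, giving 3S with H cis to the ring-fusion hydrogens) and the 2-oxidofuran at its α-carbon, and on warming the phenoxide moves the double bond into conjugation and equilibrates C-7a of the butenolide to the isomer with the C–O bond equatorial and trans to the axial methyl group (7aR), being too weak to touch C-3 of lactone B; the closest known reaction types are base-mediated enol-lactone formation from keto esters, the butenolide/2-oxidofuran equilibrium used to make 2-silyloxyfurans, and kinetic protonation of fused lactone enolates.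

**Compound list**

1 | (1R,5R)-(+)-verbenone | CC1=CC(=O)[C@@H]2C[C@H]1C2(C)C | starting material
2 | vinylmagnesium bromide | C=C[Mg]Br | starting material
3 | (1R,4S,5S)-4-ethenyl-4,6,6-trimethylbicyclo[3.1.1]heptan-2-one | O=C1C[C@@](C)(C=C)[C@H]2C[C@@H]1C2(C)C | intermediate
4 | trimethyl{[(4R,5S)-5-ethenyl-4-(2-iodopropan-2-yl)-5-methylcyclohex-1-en-1-yl]oxy}silane | C[Si](C)(C)OC1=CC[C@@H](C(C)(C)I)[C@](C)(C=C)C1 | intermediate
5 | trimethyl{[(4S,5S)-5-ethenyl-5-methyl-4-(prop-1-en-2-yl)cyclohex-1-en-1-yl]oxy}silane | C[Si](C)(C)OC1=CC[C@@H](C(C)=C)[C@](C)(C=C)C1 | intermediate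
6 | diethyl meso-2,5-dibromohexanedioate | CCOC(=O)[C@H](Br)CC[C@H](Br)C(=O)OCC | starting material
7 | diethyl 2-bromo-5-[(1R,4S,5S)-4-ethenyl-4-methyl-2-oxo-5-(prop-1-en-2-yl)cyclohexyl]hexanedioate, epimer mixture at C-2 and C-5 of the chain | CCOC(=O)C(Br)CCC(C(=O)OCC)[C@H]1C[C@@H](C(C)=C)[C@](C)(C=C)CC1=O | intermediate
8 | lithium (1R,2R,4S,5S)-2-(5-bromo-1,6-diethoxy-1,6-dioxohexan-2-yl)-5-ethenyl-5-methyl-4-(prop-1-en-2-yl)cyclohexan-1-olate (ring locants as in 9), chain epimers as in 7 | [Li+].CCOC(=O)C(Br)CCC(C(=O)OCC)[C@H]1C[C@@H](C(C)=C)[C@](C)(C=C)C[C@H]1[O-] | intermediate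
9 | diethyl 2-bromo-5-[(1R,2R,4S,5S)-4-ethenyl-4-methyl-5-(prop-1-en-2-yl)-2-(triethylsilyloxy)cyclohexyl]hexanedioate, chain epimers as in 7 | CCOC(=O)C(Br)CCC(C(=O)OCC)[C@H]1C[C@@H](C(C)=C)[C@](C)(C=C)C[C@H]1O[Si](CC)(CC)CC | intermediate
10 | (1S,5S)-(−)-verbenone | CC1=CC(=O)[C@H]2C[C@@H]1C2(C)C | starting material
11 | (1S,4R,5R)-4-ethenyl-4,6,6-trimethylbicyclo[3.1.1]heptan-2-one | O=C1C[C@](C)(C=C)[C@@H]2C[C@H]1C2(C)C | intermediate
12 | trimethyl{[(4S,5R)-5-ethenyl-4-(2-iodopropan-2-yl)-5-methylcyclohex-1-en-1-yl]oxy}silane | C[Si](C)(C)OC1=CC[C@H](C(C)(C)I)[C@@](C)(C=C)C1 | intermediate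
13 | trimethyl{[(4R,5R)-5-ethenyl-5-methyl-4-(prop-1-en-2-yl)cyclohex-1-en-1-yl]oxy}silane | C[Si](C)(C)OC1=CC[C@H](C(C)=C)[C@@](C)(C=C)C1 | intermediate
14 | diethyl 2-[(4R,5R)-4-ethenyl-4-methyl-2-oxo-5-(prop-1-en-2-yl)cyclohexyl]-5-[(1R,2R,4S,5S)-4-ethenyl-4-methyl-5-(prop-1-en-2-yl)-2-(triethylsilyloxy)cyclohexyl]hexanedioate, epimer mixture at C-1 of the oxocyclohexyl ring and at C-2 and C-5 of the chain | O=C1C[C@](C)(C=C)[C@@H](C(C)=C)CC1C(C(=O)OCC)CCC(C(=O)OCC)[C@H]2C[C@@H](C(C)=C)[C@](C)(C=C)C[C@H]2O[Si](CC)(CC)CC | intermediate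
15 | ethyl 2-[(4R,5R)-4-ethenyl-4-methyl-2-oxo-5-(prop-1-en-2-yl)cyclohexyl]-4-[(3aR,5S,6S,7aR)-6-ethenyl-6-methyl-2-oxo-5-(prop-1-en-2-yl)octahydro-1-benzofuran-3-yl]butanoate, epimer mixture at the three unassigned centres | O=C1C[C@](C)(C=C)[C@@H](C(C)=C)CC1C(C(=O)OCC)CCC3C(=O)O[C@@H]4C[C@@](C)(C=C)[C@H](C(=C)C)C[C@H]34 | intermediate
16 | dipotassium salt holding the 2-oxidofuran of half A ((5R,6R)-4,5,6,7-tetrahydro-1-benzofuran-2-olate) and the enolate of lactone B ((3aR,5S,6S,7aR)-3a,4,5,6,7,7a-hexahydro-1-benzofuran-2-olate), joined through C-3 and C-3′ by an ethane-1,2-diyl chain | [K+].[K+].C=C[C@@]1(C)CC2=C(C[C@@H]1C(=C)C)C(CCC3=C([O-])O[C@@H]4C[C@@](C)(C=C)[C@H](C(=C)C)C[C@H]34)=C([O-])O2 | intermediate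
17 | (5R,6R)-6-ethenyl-3-{2-[(3S,3aR,5S,6S,7aR)-6-ethenyl-6-methyl-2-oxo-5-(prop-1-en-2-yl)octahydro-1-benzofuran-3-yl]ethyl}-6-methyl-5-(prop-1-en-2-yl)-4,5,6,7-tetrahydro-1-benzofuran-2(3H)-one, C-3 of the unsaturated lactone unassigned | C=C[C@@]1(C)CC2=C(C[C@@H]1C(=C)C)C(CC[C@@H]3C(=O)O[C@@H]4C[C@@](C)(C=C)[C@H](C(=C)C)C[C@H]34)C(=O)O2 | intermediate
18 | (5R,6R,7aR)-6-ethenyl-3-{2-[(3S,3aR,5S,6S,7aR)-6-ethenyl-6-methyl-2-oxo-5-(prop-1-en-2-yl)octahydro-1-benzofuran-3-yl]ethyl}-6-methyl-5-(prop-1-en-2-yl)-5,6,7,7a-tetrahydro-1-benzofuran-2(4H)-one (CNP0332736.1) | C=C[C@@]1(C)C[C@H]2OC(=O)C(CC[C@@H]3C(=O)O[C@@H]4C[C@@](C)(C=C)[C@H](C(=C)C)C[C@H]34)=C2C[C@@H]1C(=C)C | target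

**Step count and weak points**

Total steps: 8. Longest linear sequence: 6 (steps 1, 2, 3, 4, 7, 8).

The three steps most likely to fail:

Step 8 (the cascade is new; the butenolide may not close under base, or the protonation may be unselective). Fallback: the rings are closed by classical dehydration and the stereochemistry is adjusted afterwards. It sets out from 14. LiOH in THF–water cleaves both ethyl esters, and acidification to pH 2 removes the silyl group and closes the saturated lactone, giving 2-[(4R,5R)-4-ethenyl-4-methyl-2-oxo-5-(prop-1-en-2-yl)cyclohexyl]-4-[(3aR,5S,6S,7aR)-6-ethenyl-6-methyl-2-oxo-5-(prop-1-en-2-yl)octahydro-1-benzofuran-3-yl]butanoic acid F4. Ac2O/NaOAc at 70 °C and then DBU turn the γ-keto acid into the conjugated butenolide, giving the bis-lactone with C-3 of the saturated lactone unassigned F5. KN(SiMe3)2 at −78 °C then comes back to the route at 16, and the phenol quench of step 8 gives 18.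

Step 7 (the ester radical may also add to the vinyl and isopropenyl groups, and both partners are advanced). Fallback: polar instead of radical alkylation. It sets out from 13. MeLi in THF cleaves the silyl enol ether to the regiodefined lithium (4R,5R)-5-ethenyl-5-methyl-4-(prop-1-en-2-yl)cyclohex-1-en-1-olate F3, which is alkylated by the α-bromo ester 9 in THF–DMPU at −78 → −20 °C (SN2 at the ester α-carbon) and so comes back to the route at 14.

Step 2 (capture of the cation by iodide and the direction of HI loss are the weak points; step 6 is its mirror image). Fallback: acetate capture and thermal elimination. It sets out from 3. BF3·OEt2/Zn(OAc)2/Ac2O opens the cyclobutane with capture of the tertiary cation by acetate, giving (4R,5S)-4-[2-(acetyloxy)propan-2-yl]-5-ethenyl-5-methylcyclohex-1-en-1-yl acetate F1. Flash vacuum pyrolysis at about 450 °C removes acetic acid toward a methyl group and gives (4S,5S)-5-ethenyl-5-methyl-4-(prop-1-en-2-yl)cyclohex-1-en-1-yl acetate F2. F2 takes the place of 5 as radical acceptor with 6 under the conditions of step 3 and so comes back to the route at 7.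

**Further compounds**

F1 | step 2 | (4R,5S)-4-[2-(acetyloxy)propan-2-yl]-5-ethenyl-5-methylcyclohex-1-en-1-yl acetate | CC(=O)OC1=CC[C@@H](C(C)(C)OC(C)=O)[C@](C)(C=C)C1
F2 | step 2 | (4S,5S)-5-ethenyl-5-methyl-4-(prop-1-en-2-yl)cyclohex-1-en-1-yl acetate | CC(=O)OC1=CC[C@@H](C(C)=C)[C@](C)(C=C)C1
F3 | step 7 | lithium (4R,5R)-5-ethenyl-5-methyl-4-(prop-1-en-2-yl)cyclohex-1-en-1-olate | [Li+].[O-]C1=CC[C@H](C(C)=C)[C@@](C)(C=C)C1
F4 | step 8 | 2-[(4R,5R)-4-ethenyl-4-methyl-2-oxo-5-(prop-1-en-2-yl)cyclohexyl]-4-[(3aR,5S,6S,7aR)-6-ethenyl-6-methyl-2-oxo-5-(prop-1-en-2-yl)octahydro-1-benzofuran-3-yl]butanoic acid, epimer mixture at the three unassigned centres | O=C1C[C@](C)(C=C)[C@@H](C(C)=C)CC1C(C(=O)O)CCC3C(=O)O[C@@H]4C[C@@](C)(C=C)[C@H](C(=C)C)C[C@H]34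
F5 | step 8 | (5R,6R,7aR)-6-ethenyl-3-{2-[(3aR,5S,6S,7aR)-6-ethenyl-6-methyl-2-oxo-5-(prop-1-en-2-yl)octahydro-1-benzofuran-3-yl]ethyl}-6-methyl-5-(prop-1-en-2-yl)-5,6,7,7a-tetrahydro-1-benzofuran-2(4H)-one, epimer mixture at C-3 of the saturated lactone | C=C[C@@]1(C)C[C@H]2OC(=O)C(CCC3C(=O)O[C@@H]4C[C@@](C)(C=C)[C@H](C(=C)C)C[C@H]34)=C2C[C@@H]1C(=C)C
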